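## Structural features

The target 26 is a tetrahydrofuran (O1, C2 to C5) substituted at every carbon: C2 carries a 4-hydroxyphenyl ring, C3 a 2,4-dihydroxybenzoyl group through the ketone carbon C7 (its aryl ring is ring A), C4 a hydroxy(4-hydroxyphenyl)methyl arm through the carbinol carbon C6, and C5 a 2,4-dihydroxyphenyl ring. C2, C3, C4 and C5 are contiguous stereocentres and C6 hangs on C4 as a fifth; all five are R, with the C2 aryl trans to the C3 acyl group and the C3, C4 and C5 substituents on one face. The halves C2/C3 and C6/C4 are the same unit, ArCH(O)–CH(C=O), with the same configuration, so the core is the opened form of a twofold-symmetric cis-fused dilactone whose carbonyl carbons are C5 and C7. The fragile points are C3, which is alpha to the ketone and beta to O1 and can epimerise or open the ring by elimination under base, and the three benzylic C–O bonds at C2, C5 and C6, each on a ring with a para (at C5 also ortho) oxygen that assists ionisation. The C5 aryl sits on the crowded face, so it must be set kinetically and kept away from acid afterwards. The real difficulty is to join ring A to C7 without an enolate or a basic organometallic at C3, once the all-cis C3/C4/C5 array exists. The key step uses the fact that in ring A the hydroxyl sits on the carbon next to the one bonded to C7: these two neighbouring ring carbons are the two ends of an aryne, so the C7–aryl bond and the aryl–O bond can both come from insertion of an aryne into the C7–O bond of a C3 carboxylate.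

## Logic of the disconnections

26 ⇒ 25. The five phenolic O–H bonds and the ring A C–H bond ortho to C7 are traced back to five O–benzyl bonds and one C–Cl bond. Benzyl masks every phenol through the organolithium, Lewis acid and fluoride steps, the chlorine is the regiochemical control of the key step, and all six bonds are returned in one hydrogenolysis. The gain is that 25 has no free phenol except the chelated one. The forward step must spare the three benzylic C–O bonds of the core and the ketone, and must trap hydrogen chloride without leaving strong base on the product.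

25 ⇒ 24. The O–H bond at C6 is replaced by an O–Si bond. The C6 oxygen must be masked while C7 is a carboxylate, or it would close back onto C7 or be arylated. The gain is a precursor with a single nucleophilic site. The demand is a removal that neither ionises C5–O1 nor deprotonates C3.

24 ⇒ 14 + 21 (through 22 and 23). The C7–aryl bond and the aryl–oxygen bond of the ring A phenol are cut together. Both can be made from a carboxylate oxygen and the carbonyl carbon already on C3, so no carbanion is needed at or next to C3. The gain is the largest of the route: ring A leaves as an achiral fragment and the core becomes a plain carboxylic acid. The forward step needs the carboxylate to add to the aryne carbon remote from chlorine, acyl transfer to beat protonation and chloride loss, and the fluoride source to spare the silyl ether.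

14 ⇒ 12 ⇒ 11 (through 13). The O–Si bond is removed and the C7 carboxyl and C6 hydroxyl are joined as a gamma-lactone. The lactone holds the C3 and C4 substituents cis and protects both functions during aryl addition and reduction. The gain is a rigid bicycle with a convex and a concave face. The demand is that silylation of the C6 hydroxyl outruns reclosure of the lactone.

11 ⇒ 10 ⇒ 6 + 8 (through 9). The C5–H and C5–aryl bonds are cut, taking C5 back to a lactone carbonyl. At that oxidation level the core is twofold-symmetric, the aryl group enters as a nucleophile, and the hydrogen enters as hydride from the convex face, which places the aryl cis to the C4 arm. The gain is a symmetric dilactone with four stereocentres in two identical pairs. The demands are addition to only one of two equivalent carbonyls, and kinetic hydride delivery with no later acid-induced inversion at C5.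

6 ⇒ 5 ⇒ 1 + 2 (through 3 and 4). The two lactone C–O bonds and the C2–C3 and C4–C6 bonds are cut. Both halves are identical, so one bis-enolate and two molecules of one aldehyde suffice. The gain is four stereocentres from two achiral commercial compounds. The demands are syn selectivity in each aldol, like configuration at C3 and C4 (only that isomer can close twice), and a separation of enantiomers, since no chiral controller is used.

21 ⇒ 20 ⇒ 16 ⇒ 15 (through 17, 18 and 19), and 8 ⇒ 7. In 21 the O–benzyl bond is cut first, then the C–Si and O–S bonds, then the C–Br bond. Bromine is placed on the symmetrical 15 before the two oxygens are differentiated, and only the oxygen next to bromine can pass silicon to carbon, so the positions of silicon and triflate are fixed unambiguously. The demands are monobromination next to chlorine, not between the hydroxyls, and a silyl shift faster than loss of lithium chloride. 8 comes from 7 by cutting two O–benzyl bonds.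

## Other disconnections considered

Alternative 1: The cut is through C2–C3 and C4–C6 at the dilactone stage, the same two bonds that step 1 makes, but under auxiliary control. Forward: the bis-imide A1 is converted with Bu2BOTf and iPr2NEt into its bis(Z)-boron enolate, which adds to two molecules of 2 to give the syn,syn bis-aldol A2; lactonisation with loss of both auxiliaries would then give 6.
- In its favour: each aldol passes through a closed chair transition state whose facial sense is set by the auxiliary on the same carbonyl, so the syn relationship, the like sense at C3/C4 and the absolute configuration come from one well-understood element, without resolution.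
- Against it here: twofold soft enolisation of a 1,4-dicarbonyl compound is uncertain, because the second deprotonation occurs next to an electron-rich enolate and gives an oxidation-prone 1,4-dioxygenated diene. The first aldolate can close onto the distal imide and remove the second enolisable position. Two equivalents of auxiliary and boron triflate are carried for a four-carbon unit, and A2 needs a further step to reach the dilactone.
- Comparison: on structure it uses the same hidden symmetry. On mechanism its stereocontrol is better founded than that of steps 1 and 2, which rely on substrate preference and a resolution; on this point the alternative is the better. On step economy the two are equal. It does nothing for the C7–ring A bond, so it is a possible replacement for steps 1 and 2 rather than a rival to step 11.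

Alternative 2: The cut removes O1–C5, C4–C5 and C2–C3 at once, so the tetrahydrofuran ring is the product of the key step. Forward: Rh2(OAc)4 decomposes the diazo ester A3, the carbonyl oxygen of 2 adds to the carbenoid, and the carbonyl ylide adds across the butenolide A4. The ester-stabilised ylide carbon (C5) bonds to the beta carbon C4 and the aldehyde carbon (C2) to the alpha carbon C3, giving the cis-fused lactone A5 with a quaternary C5.
- In its favour: it is the most convergent plan (three components, three bonds, one ring). The cis fusion follows from a concerted cycloaddition, the dipole should approach anti to the C6 aryl of A4, and the polarity of dipole and dipolarophile is matched.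
- Against it here: C5 carries one carbon too many, so the ester must be cleaved and the carboxyl removed with hydrogen delivered to the convex face (two or three more steps, with the same facial question as step 5). The configuration at C2 depends on endo/exo orientation with no strong substrate bias. Stabilised aryl ester ylides can close to epoxides or take up a second aldehyde rather than a modest dipolarophile. The ortho oxygen of A3 must be silylated, not benzylated, to prevent C–H insertion, which changes the protecting-group plan. A4 needs its own asymmetric synthesis.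
- Comparison: on structure it builds the ring directly instead of using the symmetry. On mechanism it stakes facial and endo/exo selectivity on one pericyclic step where the chosen plan has separately controllable events. On step economy its longest linear sequence could equal or undercut the chosen one; its convergence and freedom from resolution are points on which it is the better. It converges on the oxidation pattern of 11 and also leaves the C7–ring A bond unsolved.

Alternative 3: The cut is through the C2–H and C6–H bonds and the two lactone C–O bonds, back to the diketo diester A6. Forward: RuCl(p-cymene)[(R,R)-TsDPEN] with HCO2H/Et3N reduces both aryl ketones under dynamic kinetic resolution of the adjacent labile carbons, and each new hydroxyl closes onto the distal ester to give the dilactone A7, which is the same substance as 6.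
- In its favour: catalytic control of all four stereocentres and the absolute configuration, a substrate from oxidative dimerisation of one beta-keto ester, lactonisation as driving force and filter, no auxiliary and no resolution.
- Against it here: the dynamic resolution must work twice. After the first reduction and ring closure, the carbon that was alpha to the first ketone is held in a lactone and epimerises far less easily, yet the second reduction needs its alpha carbon matched and cis to the first ring; a mismatch gives half-closed or exo,endo material. A6 is a mixture of meso, chiral and enol forms, and electron-rich 4-alkoxyaryl ketones are slow in hydride transfer.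
- Comparison: on structure it uses the same twofold symmetry. On mechanism the configuration comes from the catalyst rather than from substrate preference followed by separation; on this point it is better than steps 1 and 2. On step economy it is equal or slightly better. Because A7 is identical with 6 it could replace steps 1 and 2 unchanged downstream; like Alternative 1 it does not address how ring A is joined to C7.

Key step: step 11

Remark: 14, 21 and 24 are mutually consistent and consistent with 26, so none is altered; 10 is written as the closed hemiketal (anomers unspecified), which equilibrates with its open hydroxy ketone.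

## Route

Step 1
Reactants: 1 N,N,N',N'-tetramethylbutanediamide; 2 4-(benzyloxy)benzaldehyde
Product: 5 rac-(1R*,2R*,5R*,6R*)-2,6-bis[4-(benzyloxy)phenyl]-3,7-dioxabicyclo[3.3.0]octane-4,8-dione (exo,exo racemate), via dilithium bis-enolate 3 (not isolated), via bis-aldol diamide 4 (not isolated)
Conditions: LiN(iPr)2 (2.2 equiv), THF, −78 to −20 °C; 2 (2.1 equiv), −78 °C; 2 M HCl quench; dioxane, 60 °C; crystallisation
Reagents that add atoms: none
Why: Twofold aldol addition of a succinamide bis-enolate, then acid-catalysed lactonisation of the gamma-hydroxy amides with loss of dimethylamine; each (Z)-amide enolate should add through a closed chair transition state to give the syn relationship (C2/C3 and C6/C4), which places each aryl group exo after ring closure. Only the bis-adduct with like configuration at C3 and C4 can close twice to the cis-fused bicycle, so the unlike isomer stays behind as a polar hydroxy amide and 5 is expected to crystallise as the exo,exo racemate.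

Step 2
Reactants: 5 rac-(1R*,2R*,5R*,6R*)-2,6-bis[4-(benzyloxy)phenyl]-3,7-dioxabicyclo[3.3.0]octane-4,8-dione
Product: 6 (1R,2R,5R,6R)-2,6-bis[4-(benzyloxy)phenyl]-3,7-dioxabicyclo[3.3.0]octane-4,8-dione
Conditions: preparative SFC, amylose tris(3,5-dimethylphenylcarbamate) on silica, CO2–MeOH, 40 °C
Reagents that add atoms: none
Why: Resolution of a racemate on a chiral stationary phase; no bond is made, and a rigid twofold-symmetric diaryl dilactone is the kind of analyte such phases separate, while only two cheap starting materials are sacrificed at this point. The enantiomer to be carried on is identified by X-ray analysis of a crystalline derivative that contains a centre of known configuration.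

Step 3
Reactants: 7 4-bromobenzene-1,3-diol
Product: 8 2,4-bis(benzyloxy)-1-bromobenzene
Conditions: BnBr (2.2 equiv), K2CO3, DMF, rt
Reagents that add atoms: benzyl bromide, BrCc1ccccc1
Why: Williamson etherification of both phenols; the bromine is untouched and marks the carbon that is lithiated next.

Step 4
Reactants: 8 2,4-bis(benzyloxy)-1-bromobenzene; 6 (1R,2R,5R,6R)-2,6-bis[4-(benzyloxy)phenyl]-3,7-dioxabicyclo[3.3.0]octane-4,8-dione
Product: 10 (3R,3aR,6R,6aR)-3,6-bis[4-(benzyloxy)phenyl]-4-[2,4-bis(benzyloxy)phenyl]-4-hydroxytetrahydro-1H,3H-furo[3,4-c]furan-1-one (hemiketal at C5 of the core), via aryllithium 9 (not isolated)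
Conditions: 8, n-BuLi (1.0 equiv), THF, −78 °C; added to 6 (1.3 equiv), THF, −78 °C; AcOH, −78 °C
Reagents that add atoms: none
Why: Bromine–lithium exchange, then 1,2-addition of the aryllithium to a lactone carbonyl; the tetrahedral lithium alkoxide is stable at −78 °C, so the same carbon is not attacked twice, and the two carbonyls of 6 are related by the twofold axis, so only one mono-adduct exists (6 is used in excess and recovered). The bridgehead hydrogens are not removed at this temperature, so C2, C3, C4 and C6 are untouched.

Step 5
Reactants: 10 hemiketal lactone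
Product: 11 (3R,3aS,4R,6R,6aR)-3,6-bis[4-(benzyloxy)phenyl]-4-[2,4-bis(benzyloxy)phenyl]tetrahydro-1H,3H-furo[3,4-c]furan-1-one (C5 aryl endo, cis to the C4–C6 bond)
Conditions: Et3SiH (5 equiv), BF3·OEt2 (2 equiv), CH2Cl2, −78 to −40 °C; NaHCO3 (aq) at −40 °C
Reagents that add atoms: none
Why: Ionic hydrogenation of a hemiketal through the cyclic oxocarbenium ion; hydride should enter from the convex face of the cis-fused bicycle, which leaves the C5 aryl endo (5R). Low temperature and a cold basic quench keep the Lewis acid from ionising the new, strongly donor-substituted benzylic ether.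

Step 6
Reactants: 11 bicyclic lactone
Product: 12 lithium (2R,3R,4R,5R)-2-[4-(benzyloxy)phenyl]-4-{(R)-[4-(benzyloxy)phenyl](hydroxy)methyl}-5-[2,4-bis(benzyloxy)phenyl]tetrahydrofuran-3-carboxylate
Conditions: LiOH·H2O (1.05 equiv), THF–H2O, 0 °C to rt; evaporation, azeotropic drying (PhMe)
Reagents that add atoms: lithium hydroxide, [Li+].[OH-]
Why: Saponification of a gamma-lactone by acyl–oxygen cleavage, so C6 keeps its configuration; hydroxide attacks the carbonyl much faster than it enolises C3, and once C7 is a carboxylate C3 is no longer acidic. The salt is not acidified because the free hydroxy acid would close back to 11.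

Step 7
Reactants: 12 lithium hydroxy carboxylate
Product: 14 (2R,3R,4S,5R)-2-[4-(benzyloxy)phenyl]-4-{(R)-[4-(benzyloxy)phenyl](triisopropylsilyloxy)methyl}-5-[2,4-bis(benzyloxy)phenyl]tetrahydrofuran-3-carboxylic acid, via silyl ester 13 (not isolated)
Conditions: iPr3SiOTf (3 equiv), 2,6-lutidine, CH2Cl2, −40 to 0 °C; K2CO3, MeOH–THF–H2O, 0 °C; pH 4 buffer
Reagents that add atoms: triisopropylsilyl trifluoromethanesulfonate, CC(C)[Si](C(C)C)(C(C)C)OS(=O)(=O)C(F)(F)F
Why: O-Silylation of hydroxyl and carboxylate, then selective solvolysis of the silyl ester, which is far more labile than the hindered secondary silyl ether. The silyl triflate is reactive enough for the crowded C6 hydroxyl, and the bulky silyl ester is a poor acylating agent, which disfavours reclosure to 11; the triisopropylsilyl group is chosen because it must survive fluoride in step 11.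

Step 8
Reactants: 15 5-chlorobenzene-1,3-diol
Product: 16 4-bromo-5-chlorobenzene-1,3-diol
Conditions: NBS (0.95 equiv), MeCN, −20 to 0 °C
Reagents that add atoms: N-bromosuccinimide, O=C1CCC(=O)N1Br
Why: Electrophilic aromatic bromination; the position ortho to one hydroxyl and para to the other should be preferred over the position between the two hydroxyls, by analogy with resorcinol and its 5-substituted congeners, and a slight deficit of reagent limits dibromination. Because 15 is symmetrical, this position is necessarily the one between a hydroxyl and the chlorine.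

Step 9
Reactants: 16 4-bromo-5-chlorobenzene-1,3-diol
Product: 20 3-chloro-5-hydroxy-2-(trimethylsilyl)phenyl trifluoromethanesulfonate, via bis(silyl) ether 17 (not isolated), via lithium phenoxide 18 (not isolated), via silyl ether triflate 19 (not isolated)
Conditions: (Me3Si)2NH, 80 °C, evaporation; n-BuLi (1.05 equiv), THF, −100 °C; Tf2O, −100 to −78 °C; citric acid, MeOH–H2O, 0 °C
Reagents that add atoms: hexamethyldisilazane, C[Si](C)(C)N[Si](C)(C)C; trifluoromethanesulfonic anhydride, O=S(=O)(OS(=O)(=O)C(F)(F)F)C(F)(F)F
Why: O-Silylation, bromine–lithium exchange and retro-Brook rearrangement (1,3 shift of silicon from oxygen to carbon), then O-triflation; only the oxygen next to the lithiated carbon can deliver silicon, so the trimethylsilyl group ends between chlorine and the oxygen that becomes the triflate. At −100 °C the silyl shift should outrun loss of LiCl from the ortho-chloroaryllithium, and the remaining aryl silyl ether is hydrolysed in the mildly acidic work-up.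

Step 10
Reactants: 20 3-chloro-5-hydroxy-2-(trimethylsilyl)phenyl trifluoromethanesulfonate
Product: 21 5-(benzyloxy)-3-chloro-2-(trimethylsilyl)phenyl trifluoromethanesulfonate
Conditions: BnOH, PPh3, diisopropyl azodicarboxylate, THF, 0 °C to rt
Reagents that add atoms: benzyl alcohol, OCc1ccccc1
Why: Mitsunobu etherification of the phenol under neutral conditions, so that neither base nor fluoride touches the silyl triflate.

Step 11
Reactants: 14 (2R,3R,4S,5R)-tetrahydrofuran-3-carboxylic acid with the C6 triisopropylsilyl ether; 21 5-(benzyloxy)-3-chloro-2-(trimethylsilyl)phenyl trifluoromethanesulfonate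
Product: 24 [4-(benzyloxy)-2-chloro-6-hydroxyphenyl][(2R,3R,4S,5R)-2-[4-(benzyloxy)phenyl]-4-{(R)-[4-(benzyloxy)phenyl](triisopropylsilyloxy)methyl}-5-[2,4-bis(benzyloxy)phenyl]tetrahydrofuran-3-yl]methanone, via caesium carboxylate 22 (not isolated), via aryne 23 (not isolated)
Conditions: 14, Cs2CO3 (0.5 equiv), MeOH, rt, evaporation, azeotropic drying (PhMe); 21 (1.3 equiv), CsF (3 equiv), THF, 80 °C, sealed; AcOH (1.1 equiv), 0 °C
Reagents that add atoms: none
Why: Fluoride attacks silicon in 21 and triflate leaves from the neighbouring carbon, giving aryne 23; the carboxylate oxygen of 22 adds to the aryne carbon remote from chlorine, because the developing aryl anion then sits next to the inductively withdrawing chlorine, the carbon towards which the distorted triple bond is already polarised (the 5-benzyloxy group has only a weak, opposite bias and is overridden). The ortho-(acyloxy)aryl anion then attacks its own ester carbonyl through a four-membered transition state and the tetrahedral intermediate opens to the phenoxide, so C7 moves from oxygen to the carbon between chlorine and the new phenoxide oxygen, an anionic ortho-Fries-type acyl shift. The closest known reaction type is the insertion of arynes into the C–O bond of carboxylic acids to give ortho-hydroxyaryl ketones with CsF in THF at elevated temperature. No ring closes and no stereocentre is formed; the two new bonds are aryl–O and C7–aryl. Acyl transfer must win over protonation (the preformed, dried caesium salt removes the only acidic proton), over chloride loss from the ortho-chloroaryl anion (the intramolecular acyl shift should be faster), and over a second arylation (only a small excess of 21, and the product phenoxide is chelated to the ketone and flanked by it). C3 is never an enolate: as the alpha carbon of a carboxylate it is not acidic, and in the product the ketone is conjugated with a phenoxide, which lowers the acidity of C3–H, so the 3R configuration and the beta-alkoxy ketone should survive. Sparingly soluble CsF in THF and the bulk of the triisopropylsilyl group should spare the C6 silyl ether. The benzyloxy group ends para to C7 and meta to the new hydroxyl, which becomes the 2,4-dihydroxy pattern once chlorine is removed.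

Step 12
Reactants: 24 silyl-protected chloro ketone
Product: 25 [4-(benzyloxy)-2-chloro-6-hydroxyphenyl][(2R,3R,4R,5R)-2-[4-(benzyloxy)phenyl]-4-{(R)-[4-(benzyloxy)phenyl](hydroxy)methyl}-5-[2,4-bis(benzyloxy)phenyl]tetrahydrofuran-3-yl]methanone
Conditions: HF·pyridine, pyridine, THF, 0 °C to rt
Reagents that add atoms: none
Why: Fluoride cleavage of the silyl ether with pyridine-buffered HF, which is not basic enough to touch C3 and not acidic enough to ionise the C2 or C5 benzylic ethers. The ortho-hydroxyaryl ketone is held open by its hydrogen bond and should not close to a hemiketal with the freed hydroxyl.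

Step 13
Reactants: 25 pentabenzyl chloro ketone
Product: 26 (2,4-dihydroxyphenyl)[(2R,3R,4R,5R)-5-(2,4-dihydroxyphenyl)-4-[(R)-hydroxy(4-hydroxyphenyl)methyl]-2-(4-hydroxyphenyl)tetrahydrofuran-3-yl]methanone
Conditions: H2 (1 atm), Pd/C (10% palladium on carbon), Et3N (1.1 equiv), EtOAc–MeOH, rt; filtration
Reagents that add atoms: none
Why: Hydrogenolysis on palladium cleaves the five aryl benzyl ethers and the aryl C–Cl bond in one operation, the amine taking up HCl so that the medium never becomes acidic and ending as its hydrochloride so that little free base remains. Benzylic alcohols and cyclic benzylic ethers are cleaved much more slowly than aryl benzyl ethers under these neutral to weakly basic conditions at one atmosphere.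

## Compound list

1 | N,N,N',N'-tetramethylbutanediamide | CN(C)C(=O)CCC(=O)N(C)C | starting material
2 | 4-(benzyloxy)benzaldehyde | O=Cc1ccc(OCc2ccccc2)cc1 | starting material
3 | dilithium (1Z,3Z)-1,4-bis(dimethylamino)buta-1,3-diene-1,4-diolate | [Li+].[Li+].[O-]/C(N(C)C)=C\C=C(/[O-])N(C)C | intermediate
4 | rac-(2R*,3R*)-2,3-bis{(R*)-[4-(benzyloxy)phenyl](hydroxy)methyl}-N,N,N',N'-tetramethylbutanediamide (syn,syn; racemate, one enantiomer drawn) | CN(C)C(=O)[C@@H]([C@@H](O)c1ccc(OCc2ccccc2)cc1)[C@H]([C@@H](O)c1ccc(OCc2ccccc2)cc1)C(=O)N(C)C | intermediate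
5 | rac-(1R*,2R*,5R*,6R*)-2,6-bis[4-(benzyloxy)phenyl]-3,7-dioxabicyclo[3.3.0]octane-4,8-dione (exo,exo; racemate, one enantiomer drawn) | O=C2[C@@H]1[C@H]([C@@H](O2)c3ccc(OCc4ccccc4)cc3)C(=O)O[C@H]1c1ccc(OCc2ccccc2)cc1 | intermediate
6 | (1R,2R,5R,6R)-2,6-bis[4-(benzyloxy)phenyl]-3,7-dioxabicyclo[3.3.0]octane-4,8-dione (single enantiomer) | O=C2[C@@H]1[C@H]([C@@H](O2)c3ccc(OCc4ccccc4)cc3)C(=O)O[C@H]1c1ccc(OCc2ccccc2)cc1 | intermediate
7 | 4-bromobenzene-1,3-diol | Oc1ccc(Br)c(O)c1 | starting material
8 | 2,4-bis(benzyloxy)-1-bromobenzene | Brc1ccc(OCc2ccccc2)cc1OCc1ccccc1 | intermediate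
9 | [2,4-bis(benzyloxy)phenyl]lithium | [Li]c1ccc(OCc2ccccc2)cc1OCc1ccccc1 | intermediate
10 | (3R,3aR,6R,6aR)-3,6-bis[4-(benzyloxy)phenyl]-4-[2,4-bis(benzyloxy)phenyl]-4-hydroxytetrahydro-1H,3H-furo[3,4-c]furan-1-one (anomers at the hemiketal carbon) | O=C2[C@@H]1[C@H]([C@@H](O2)c3ccc(OCc4ccccc4)cc3)C(O)(c3ccc(OCc4ccccc4)cc3OCc3ccccc3)O[C@H]1c1ccc(OCc2ccccc2)cc1 | intermediate
11 | (3R,3aS,4R,6R,6aR)-3,6-bis[4-(benzyloxy)phenyl]-4-[2,4-bis(benzyloxy)phenyl]tetrahydro-1H,3H-furo[3,4-c]furan-1-one | O=C2[C@@H]1[C@H]([C@@H](O2)c3ccc(OCc4ccccc4)cc3)[C@H](c3ccc(OCc4ccccc4)cc3OCc3ccccc3)O[C@H]1c1ccc(OCc2ccccc2)cc1 | intermediate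
12 | lithium (2R,3R,4R,5R)-2-[4-(benzyloxy)phenyl]-4-{(R)-[4-(benzyloxy)phenyl](hydroxy)methyl}-5-[2,4-bis(benzyloxy)phenyl]tetrahydrofuran-3-carboxylate | [Li+].[O-]C(=O)[C@@H]1[C@H]([C@@H](O)c2ccc(OCc3ccccc3)cc2)[C@H](c2ccc(OCc3ccccc3)cc2OCc2ccccc2)O[C@H]1c1ccc(OCc2ccccc2)cc1 | intermediate
13 | triisopropylsilyl (2R,3R,4S,5R)-2-[4-(benzyloxy)phenyl]-4-{(R)-[4-(benzyloxy)phenyl](triisopropylsilyloxy)methyl}-5-[2,4-bis(benzyloxy)phenyl]tetrahydrofuran-3-carboxylate | CC(C)[Si](C(C)C)(C(C)C)OC(=O)[C@@H]1[C@H]([C@@H](O[Si](C(C)C)(C(C)C)C(C)C)c2ccc(OCc3ccccc3)cc2)[C@H](c2ccc(OCc3ccccc3)cc2OCc2ccccc2)O[C@H]1c1ccc(OCc2ccccc2)cc1 | intermediate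
14 | (2R,3R,4S,5R)-2-[4-(benzyloxy)phenyl]-4-{(R)-[4-(benzyloxy)phenyl](triisopropylsilyloxy)methyl}-5-[2,4-bis(benzyloxy)phenyl]tetrahydrofuran-3-carboxylic acid | OC(=O)[C@@H]1[C@H]([C@@H](O[Si](C(C)C)(C(C)C)C(C)C)c2ccc(OCc3ccccc3)cc2)[C@H](c2ccc(OCc3ccccc3)cc2OCc2ccccc2)O[C@H]1c1ccc(OCc2ccccc2)cc1 | intermediate
15 | 5-chlorobenzene-1,3-diol | Oc1cc(O)cc(Cl)c1 | starting material
16 | 4-bromo-5-chlorobenzene-1,3-diol | Oc1cc(O)c(Br)c(Cl)c1 | intermediate
17 | 4-bromo-5-chloro-1,3-bis(trimethylsilyloxy)benzene | C[Si](C)(C)Oc1cc(O[Si](C)(C)C)c(Br)c(Cl)c1 | intermediate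
18 | lithium 3-chloro-2-(trimethylsilyl)-5-(trimethylsilyloxy)phenolate | [Li+].[O-]c1cc(O[Si](C)(C)C)cc(Cl)c1[Si](C)(C)C | intermediate
19 | 3-chloro-2-(trimethylsilyl)-5-(trimethylsilyloxy)phenyl trifluoromethanesulfonate | C[Si](C)(C)Oc1cc(Cl)c([Si](C)(C)C)c(OS(=O)(=O)C(F)(F)F)c1 | intermediate
20 | 3-chloro-5-hydroxy-2-(trimethylsilyl)phenyl trifluoromethanesulfonate | Oc1cc(Cl)c([Si](C)(C)C)c(OS(=O)(=O)C(F)(F)F)c1 | intermediate
21 | 5-(benzyloxy)-3-chloro-2-(trimethylsilyl)phenyl trifluoromethanesulfonate | C[Si](C)(C)c1c(Cl)cc(OCc2ccccc2)cc1OS(=O)(=O)C(F)(F)F | intermediate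
22 | caesium (2R,3R,4S,5R)-2-[4-(benzyloxy)phenyl]-4-{(R)-[4-(benzyloxy)phenyl](triisopropylsilyloxy)methyl}-5-[2,4-bis(benzyloxy)phenyl]tetrahydrofuran-3-carboxylate | [Cs+].[O-]C(=O)[C@@H]1[C@H]([C@@H](O[Si](C(C)C)(C(C)C)C(C)C)c2ccc(OCc3ccccc3)cc2)[C@H](c2ccc(OCc3ccccc3)cc2OCc2ccccc2)O[C@H]1c1ccc(OCc2ccccc2)cc1 | intermediate
23 | 5-(benzyloxy)-3-chlorobenzyne (5-(benzyloxy)-3-chloro-1,2-didehydrobenzene) | ClC1=CC(OCc2ccccc2)=CC#C1 | intermediate
24 | [4-(benzyloxy)-2-chloro-6-hydroxyphenyl][(2R,3R,4S,5R)-2-[4-(benzyloxy)phenyl]-4-{(R)-[4-(benzyloxy)phenyl](triisopropylsilyloxy)methyl}-5-[2,4-bis(benzyloxy)phenyl]tetrahydrofuran-3-yl]methanone | O=C(c1c(Cl)cc(OCc2ccccc2)cc1O)[C@@H]1[C@H]([C@@H](O[Si](C(C)C)(C(C)C)C(C)C)c2ccc(OCc3ccccc3)cc2)[C@H](c2ccc(OCc3ccccc3)cc2OCc2ccccc2)O[C@H]1c1ccc(OCc2ccccc2)cc1 | intermediate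
25 | [4-(benzyloxy)-2-chloro-6-hydroxyphenyl][(2R,3R,4R,5R)-2-[4-(benzyloxy)phenyl]-4-{(R)-[4-(benzyloxy)phenyl](hydroxy)methyl}-5-[2,4-bis(benzyloxy)phenyl]tetrahydrofuran-3-yl]methanone | O=C(c1c(Cl)cc(OCc2ccccc2)cc1O)[C@@H]1[C@H]([C@@H](O)c2ccc(OCc3ccccc3)cc2)[C@H](c2ccc(OCc3ccccc3)cc2OCc2ccccc2)O[C@H]1c1ccc(OCc2ccccc2)cc1 | intermediate
26 | (2,4-dihydroxyphenyl)[(2R,3R,4R,5R)-5-(2,4-dihydroxyphenyl)-4-[(R)-hydroxy(4-hydroxyphenyl)methyl]-2-(4-hydroxyphenyl)tetrahydrofuran-3-yl]methanone | O=C(c1ccc(O)cc1O)[C@@H]1[C@H]([C@@H](O)c2ccc(O)cc2)[C@H](c2ccc(O)cc2O)O[C@H]1c1ccc(O)cc1 | target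

## Step count and least certain steps

Total: 13 steps. Longest linear sequence: 9 steps (1, 2, 4, 5, 6, 7, 11, 12, 13).

Step 11 (key step).
- What may go wrong: protonation of the aryl anion before acyl transfer if any proton source remains, which stops at O-arylation; loss of chloride from the ortho-chloroaryl anion and further aryne chemistry; addition of the carboxylate to the wrong aryne carbon; fluoride-induced silyl transfer from the C6 oxygen to the carboxylate and reclosure to the lactone; a second arylation of the product phenoxide.
- Fallback (known chemistry), from 14 to 26: amide coupling with N,O-dimethylhydroxylamine gives the N-methoxy-N-methylamide F1. Aryllithium 9 (from 8) adds at −78 °C, and the chelated adduct is quenched cold with acid to release the 2,4-bis(benzyloxy)phenyl ketone F2. HF·pyridine gives the alcohol F3, and hydrogenolysis on Pd/C, now without chlorine and therefore without base, gives 26.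

Step 1.
- What may go wrong: loss of relative stereocontrol — anti leakage in either aldol, reversal of the aldol addition of the aromatic aldehyde, and above all the wrong facial sense in the second addition, giving a backbone that cannot close twice.
- Fallback, from 2 to 5: a Mukaiyama aldol on a cyclic bis-enolate equivalent. 2,5-Bis(trimethylsilyloxy)furan F4 (from succinic anhydride, Me3SiCl, Et3N, ZnCl2) reacts with two equivalents of 2 and TiCl4 at −78 °C. The first side chain on the five-membered ring directs the second aldehyde to the opposite face and fixes the like backbone in the trans bis-aldol anhydride F5. Aqueous acid opens the anhydride and closes both lactones.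

Step 2.
- What may go wrong: incomplete separation or low throughput on the chiral phase, or a wrong assignment of which eluted enantiomer is which.
- Fallback, from 5 to 6: covalent resolution. Aminolysis of both lactones with (S)-1-phenylethylamine (2-hydroxypyridine catalysis, 80 °C) gives diastereomeric bis(hydroxy amides). The (2R,3R) diastereomer F6 is separated by crystallisation or chromatography on silica and its configuration read from X-ray analysis against the known amine centres. TsOH·H2O in toluene at 80 °C closes both lactones again and releases the amine.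

Step 5.
- What may go wrong: poor facial selectivity of hydride delivery; Lewis-acid ionisation of the new C5–O1 bond with reclosure to the more stable C5 epimer; further reductive opening of that bond by the silane.
- Fallback, from 10 to 11: a neutral radical reduction. PhSH with catalytic BF3·OEt2 at −78 °C converts 10 into the phenylthio ketal F7. Bu3SnH with azobisisobutyronitrile in toluene at 80 °C generates the planar C5 radical, which should take hydrogen from the convex face with no acid present once the stereocentre exists.

Step 7.
- What may go wrong: reclosure of the lactone competing with O-silylation, because the carboxylate is silylated first and then sits as an activated ester next to the free hydroxyl; incomplete silylation of the hindered C6 hydroxyl.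
- Fallback, from 12 to 14: a stable ester in place of the transient silyl ester. Alkylation of the carboxylate with allyl bromide in DMF at 0 °C gives the allyl hydroxy ester F8, which is silylated at once (iPr3SiOTf, 2,6-lutidine) to the allyl ester silyl ether F9. Pd(PPh3)4 with morpholine removes the allyl group.

Step 13.
- What may go wrong: over-reduction by hydrogenolysis of the C6–OH bond or of the ring C–O bonds once the para phenols are free; incomplete loss of chlorine; base-promoted inversion at C5 or C3 in the free polyphenol.
- Fallback, from 24 to 26: reverse the order of the last two steps. Hydrogenolysis of 24 (H2, Pd/C, NaOAc, EtOAc–MeOH) with the silyl ether still shielding the C6–O bond gives the silyl ether pentaphenol F10. HF·pyridine buffered with pyridine then removes the silyl group.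

## Further compounds

F1 | step 11 | (2R,3R,4S,5R)-2-[4-(benzyloxy)phenyl]-4-{(R)-[4-(benzyloxy)phenyl](triisopropylsilyloxy)methyl}-5-[2,4-bis(benzyloxy)phenyl]-N-methoxy-N-methyltetrahydrofuran-3-carboxamide | CON(C)C(=O)[C@@H]1[C@H]([C@@H](O[Si](C(C)C)(C(C)C)C(C)C)c2ccc(OCc3ccccc3)cc2)[C@H](c2ccc(OCc3ccccc3)cc2OCc2ccccc2)O[C@H]1c1ccc(OCc2ccccc2)cc1
F2 | step 11 | [2,4-bis(benzyloxy)phenyl] ketone at C7 with the C6 triisopropylsilyl ether | O=C(c1ccc(OCc2ccccc2)cc1OCc1ccccc1)[C@@H]1[C@H]([C@@H](O[Si](C(C)C)(C(C)C)C(C)C)c2ccc(OCc3ccccc3)cc2)[C@H](c2ccc(OCc3ccccc3)cc2OCc2ccccc2)O[C@H]1c1ccc(OCc2ccccc2)cc1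
F3 | step 11 | [2,4-bis(benzyloxy)phenyl] ketone at C7 with free C6 hydroxyl (hexabenzyl ether of 26) | O=C(c1ccc(OCc2ccccc2)cc1OCc1ccccc1)[C@@H]1[C@H]([C@@H](O)c2ccc(OCc3ccccc3)cc2)[C@H](c2ccc(OCc3ccccc3)cc2OCc2ccccc2)O[C@H]1c1ccc(OCc2ccccc2)cc1
F4 | step 1 | 2,5-bis(trimethylsilyloxy)furan | C[Si](C)(C)Oc1ccc(O[Si](C)(C)C)o1
F5 | step 1 | rac-trans-3,4-bis{[4-(benzyloxy)phenyl](hydroxy)methyl}dihydrofuran-2,5-dione (racemate, one enantiomer drawn) | O=C1OC(=O)[C@@H]([C@@H](O)c2ccc(OCc3ccccc3)cc2)[C@@H]1[C@@H](O)c1ccc(OCc2ccccc2)cc1
F6 | step 2 | (2R,3R)-2,3-bis{(R)-[4-(benzyloxy)phenyl](hydroxy)methyl}-N,N'-bis[(S)-1-phenylethyl]butanediamide | O=C(N[C@@H](C)c1ccccc1)[C@@H]([C@@H](O)c1ccc(OCc2ccccc2)cc1)[C@H]([C@@H](O)c1ccc(OCc2ccccc2)cc1)C(=O)N[C@@H](C)c1ccccc1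
F7 | step 5 | (3R,3aR,6R,6aR)-3,6-bis[4-(benzyloxy)phenyl]-4-[2,4-bis(benzyloxy)phenyl]-4-(phenylsulfanyl)tetrahydro-1H,3H-furo[3,4-c]furan-1-one (anomers) | O=C2[C@@H]1[C@H]([C@@H](O2)c3ccc(OCc4ccccc4)cc3)C(Sc3ccccc3)(c3ccc(OCc4ccccc4)cc3OCc3ccccc3)O[C@H]1c1ccc(OCc2ccccc2)cc1
F8 | step 7 | allyl (2R,3R,4R,5R)-2-[4-(benzyloxy)phenyl]-4-{(R)-[4-(benzyloxy)phenyl](hydroxy)methyl}-5-[2,4-bis(benzyloxy)phenyl]tetrahydrofuran-3-carboxylate | C=CCOC(=O)[C@@H]1[C@H]([C@@H](O)c2ccc(OCc3ccccc3)cc2)[C@H](c2ccc(OCc3ccccc3)cc2OCc2ccccc2)O[C@H]1c1ccc(OCc2ccccc2)cc1
F9 | step 7 | allyl (2R,3R,4S,5R)-2-[4-(benzyloxy)phenyl]-4-{(R)-[4-(benzyloxy)phenyl](triisopropylsilyloxy)methyl}-5-[2,4-bis(benzyloxy)phenyl]tetrahydrofuran-3-carboxylate | C=CCOC(=O)[C@@H]1[C@H]([C@@H](O[Si](C(C)C)(C(C)C)C(C)C)c2ccc(OCc3ccccc3)cc2)[C@H](c2ccc(OCc3ccccc3)cc2OCc2ccccc2)O[C@H]1c1ccc(OCc2ccccc2)cc1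
F10 | step 13 | C6 triisopropylsilyl ether of 26 | O=C(c1ccc(O)cc1O)[C@@H]1[C@H]([C@@H](O[Si](C(C)C)(C(C)C)C(C)C)c2ccc(O)cc2)[C@H](c2ccc(O)cc2O)O[C@H]1c1ccc(O)cc1
A1 | alternative 1 | 3,3'-(butanedioyl)bis[(4R)-4-benzyl-1,3-oxazolidin-2-one] | O=C(CCC(=O)N1[C@H](Cc2ccccc2)COC1=O)N1[C@H](Cc2ccccc2)COC1=O
A2 | alternative 1 | twofold-symmetric syn,syn bis-aldol bis-imide | O=C(N1[C@H](Cc2ccccc2)COC1=O)[C@@H]([C@@H](O)c1ccc(OCc2ccccc2)cc1)[C@H]([C@@H](O)c1ccc(OCc2ccccc2)cc1)C(=O)N1[C@H](Cc2ccccc2)COC1=O
A3 | alternative 2 | 2,2,2-trichloroethyl 2-[2,4-bis(tert-butyldimethylsilyloxy)phenyl]-2-diazoacetate | [N-]=[N+]=C(C(=O)OCC(Cl)(Cl)Cl)c1ccc(O[Si](C)(C)C(C)(C)C)cc1O[Si](C)(C)C(C)(C)C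
A4 | alternative 2 | (5R)-5-[4-(benzyloxy)phenyl]furan-2(5H)-one | O=C1C=C[C@@H](O1)c1ccc(OCc2ccccc2)cc1
A5 | alternative 2 | cis-fused tetrahydrofuran lactone with quaternary C5 (ester endo) | O=C2[C@@H]1[C@H]([C@@H](O2)c3ccc(OCc4ccccc4)cc3)[C@@](C(=O)OCC(Cl)(Cl)Cl)(c3ccc(O[Si](C)(C)C(C)(C)C)cc3O[Si](C)(C)C(C)(C)C)O[C@H]1c1ccc(OCc2ccccc2)cc1
A6 | alternative 3 | diethyl 2,3-bis[4-(benzyloxy)benzoyl]butanedioate (configurationally labile mixture) | CCOC(=O)C(C(=O)c1ccc(OCc2ccccc2)cc1)C(C(=O)c1ccc(OCc2ccccc2)cc1)C(=O)OCC
A7 | alternative 3 | (1R,2R,5R,6R)-2,6-bis[4-(benzyloxy)phenyl]-3,7-dioxabicyclo[3.3.0]octane-4,8-dione (exo,exo) | O=C2[C@@H]1[C@H]([C@@H](O2)c3ccc(OCc4ccccc4)cc3)C(=O)O[C@H]1c1ccc(OCc2ccccc2)cc1
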